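The route cuts the C4–C4a bond of ring C. Ring A activates C4a three times over. It is flanked by the O-bearing carbons C5 and C8a and stands para to C7–O, so C4 can acylate it at the very end. One intramolecular Friedel–Crafts acylation closes the pyranone and completes the protected diprenylflavonol skeleton. The precursor is an (E)-2-(MOM-oxy)-3-aryl-3-aryloxyacrylic acid whose carboxyl group stands cis to a symmetrical 3,5-bis(MOM-oxy)phenoxy group. It is assembled from a diprenylbenzoic acid, MOM-protected methyl glycolate and phloroglucinol bis-MOM ether. The prenyl groups come from a double Stille coupling.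

Key step: step 10

Remark on geometry: the target has no stereocentre. All acyclic tetrasubstituted alkenes are drawn as E isomers, with the carboxyl-type group cis to the oxygen substituent at C3 (OMOM outranks the carboxyl carbon at C2, and oxygen outranks aryl at C3). It is assumed that any Z isomer can be carried along, because the ring closure is stereoconvergent.

Step 1
Reactants: 1 phloroglucinol
Product: 2 3,5-bis(methoxymethoxy)phenol
Conditions: MOMCl (2.0 equiv), iPr2NEt (2.2 equiv), DMF, 0 °C → rt; chromatography
Reagents that add atoms: chloromethyl methyl ether (MOMCl), COCCl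
Why: Williamson-type O-alkylation of the threefold symmetrical triphenol with two equivalents of the acetal chloride should give the bis-ether as the main member of a statistical set that is separable on silica, and the cheap starting material makes this the one place where selectivity is bought with material.

Step 2
Reactants: 3 methyl glycolate
Product: 4 methyl 2-(methoxymethoxy)acetate
Conditions: MOMCl, iPr2NEt, CH2Cl2, 0 °C → rt
Reagents that add atoms: chloromethyl methyl ether (MOMCl), COCCl
Why: Standard acetal protection (O-alkylation of a primary alcohol by MOMCl under a hindered amine base) leaves the methyl ester untouched and supplies C3 and C4 of the flavonol together with the masked 3-hydroxyl group.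

Step 3
Reactants: 5 methyl 4-hydroxy-3,5-diiodobenzoate
Product: 6 methyl 3,5-diiodo-4-(methoxymethoxy)benzoate
Conditions: MOMCl, iPr2NEt, CH2Cl2, 0 °C → rt
Reagents that add atoms: chloromethyl methyl ether (MOMCl), COCCl
Why: Williamson-type O-alkylation of an acidic, fully ionised 2,6-diiodophenol by the small and very reactive MOMCl masks the phenol before the palladium and enolate chemistry, while the two iodine atoms already mark the positions of both prenyl groups.

Step 4
Reactants: 6 methyl 3,5-diiodo-4-(methoxymethoxy)benzoate; 7 tributyl(3-methylbut-2-enyl)stannane (2.5 equiv)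
Product: 8 methyl 4-(methoxymethoxy)-3,5-bis(3-methylbut-2-enyl)benzoate
Conditions: Pd(PPh3)4 (5 mol %), DMF, 90 °C
Reagents that add atoms: none
Why: Twofold Stille cross-coupling, in which zerovalent palladium inserts into the carbon–iodine bonds (activated by the para ester), the allylic stannane transmetalates and reductive elimination at the unsubstituted allyl terminus should give the linear prenyl arene, which avoids the O/C and mono/di selectivity problems of phenolate prenylation.

Step 5
Reactants: 8 methyl 4-(methoxymethoxy)-3,5-bis(3-methylbut-2-enyl)benzoate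
Product: 9 4-(methoxymethoxy)-3,5-bis(3-methylbut-2-enyl)benzoic acid
Conditions: LiOH, THF/MeOH/H2O, 50 °C; then cold dilute HCl to pH 4
Reagents that add atoms: lithium hydroxide (LiOH), [Li+].[OH-]
Why: Ordinary saponification (acyl–oxygen ester hydrolysis), to which aryl MOM ethers and isolated trisubstituted alkenes are inert, followed by a brief cold acidification that the acetal tolerates.

Step 6
Reactants: 9 4-(methoxymethoxy)-3,5-bis(3-methylbut-2-enyl)benzoic acid; 4 methyl 2-(methoxymethoxy)acetate (3.3 equiv)
Product: 12 methyl 2-(methoxymethoxy)-3-[4-(methoxymethoxy)-3,5-bis(3-methylbut-2-enyl)phenyl]-3-oxopropanoate (racemic), via lithium enolate 10 (not isolated), via acyl imidazolide 11 (not isolated)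
Conditions: 9, 1,1'-carbonyldiimidazole, THF, rt; added to 10 [from 4, LiN(iPr)2 (3.3 equiv), THF, −78 °C]; −78 → −30 °C; aq NH4Cl
Reagents that add atoms: 1,1'-carbonyldiimidazole, O=C(n1ccnc1)n1ccnc1 (imidazolyl group of 11 only); LiN(iPr)2, [Li+].CC(C)[N-]C(C)C (lithium of 10 only); no atom of either remains in 12
Why: Crossed Claisen condensation in the form of C-acylation of a preformed ester enolate by a non-enolisable acyl imidazolide, in which the surplus enolate takes up the imidazole N–H and the acidic proton of the β-keto ester; the new C2 stereocentre is formed racemic and disappears in step 7.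

Step 7
Reactants: 12 methyl 2-(methoxymethoxy)-3-[4-(methoxymethoxy)-3,5-bis(3-methylbut-2-enyl)phenyl]-3-oxopropanoate
Product: 13 methyl (E)-2-(methoxymethoxy)-3-[4-(methoxymethoxy)-3,5-bis(3-methylbut-2-enyl)phenyl]-3-(4-methylphenyl)sulfonyloxyprop-2-enoate
Conditions: TsCl, N-methylimidazole, LiOH, PhCl, 0 °C → rt
Reagents that add atoms: p-toluenesulfonyl chloride (TsCl), Cc1ccc(cc1)S(=O)(=O)Cl
Why: Stereoselective enol tosylation of a β-keto ester, in which the lithium-chelated enolate is O-sulfonylated by the N-tosylimidazolium salt formed from TsCl and N-methylimidazole, which should place the tosyloxy group cis to the ester (E by the sequence rules, since OMOM outranks CO2Me).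

Step 8
Reactants: 13 methyl (E)-2-(methoxymethoxy)-3-[4-(methoxymethoxy)-3,5-bis(3-methylbut-2-enyl)phenyl]-3-(4-methylphenyl)sulfonyloxyprop-2-enoate; 2 3,5-bis(methoxymethoxy)phenol
Product: 14 methyl (E)-3-[3,5-bis(methoxymethoxy)phenoxy]-2-(methoxymethoxy)-3-[4-(methoxymethoxy)-3,5-bis(3-methylbut-2-enyl)phenyl]prop-2-enoate
Conditions: Cs2CO3, DMF, rt → 50 °C
Reagents that add atoms: none
Why: Nucleophilic vinylic substitution by addition–elimination, in which the phenoxide of 2 adds to the ester-activated β-carbon and the resulting ester enolate expels tosylate, normally with retention, while the lack of α- and γ-hydrogen atoms rules out elimination to an alkyne or allene.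

Step 9
Reactants: 14 methyl (E)-3-[3,5-bis(methoxymethoxy)phenoxy]-2-(methoxymethoxy)-3-[4-(methoxymethoxy)-3,5-bis(3-methylbut-2-enyl)phenyl]prop-2-enoate
Product: 15 (E)-3-[3,5-bis(methoxymethoxy)phenoxy]-2-(methoxymethoxy)-3-[4-(methoxymethoxy)-3,5-bis(3-methylbut-2-enyl)phenyl]prop-2-enoic acid
Conditions: LiOH, THF/H2O, 45 °C; then cold dilute HCl to pH 4–5 under EtOAc
Reagents that add atoms: lithium hydroxide (LiOH), [Li+].[OH-]
Why: Saponification as practised on β-aryloxycinnamic esters, where the doubly oxygenated, fully substituted alkene is a poor conjugate acceptor, so hydroxide should attack the ester carbonyl and not displace the aryloxide, methanol is left out to avoid alkoxide exchange at C3, and the cold two-phase acidification spares the enol acetal.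

Step 10
Reactants: 15 (E)-3-[3,5-bis(methoxymethoxy)phenoxy]-2-(methoxymethoxy)-3-[4-(methoxymethoxy)-3,5-bis(3-methylbut-2-enyl)phenyl]prop-2-enoic acid
Product: 18 3,5,7-tris(methoxymethoxy)-2-[4-(methoxymethoxy)-3,5-bis(3-methylbut-2-enyl)phenyl]chromen-4-one, via acid chloride 16 (not isolated), via acyl triflate 17 (not isolated)
Conditions: 1-chloro-N,N,2-trimethylprop-1-en-1-amine (1.05 equiv), CH2Cl2, 0 °C; volatiles stripped; 2,6-di-tert-butyl-4-methylpyridine (2 equiv), AgOTf (1.2 equiv), CH2Cl2 (0.01 M), −40 → 0 °C
Reagents that add atoms: 1-chloro-N,N,2-trimethylprop-1-en-1-amine, CC(C)=C(Cl)N(C)C (chlorine of 16 only); AgOTf, [Ag+].[O-]S(=O)(=O)C(F)(F)F (triflate of 17 only); no atom of either remains in 18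
Why: The chloroenamine turns the acid into acid chloride 16 without releasing acid (its excess is stripped so that silver cannot convert it into a keteniminium salt), AgOTf abstracts chloride to give acyl triflate 17, in effect an acylium ion pair, the acyl carbon C4 is attacked by the ring-A carbon ortho to the ether oxygen, and the arenium ion hands its proton to the hindered pyridine. The closest known reaction type is the intramolecular Friedel–Crafts acylation of β-aryloxyacrylic and β-aryloxycinnamic acids to chromones and flavones, run here with a silver-activated acid chloride under buffering in place of a strong protic or Lewis acid. Ring C closes in a six-membered, 6-exo mode at the acyl carbon (the C=O stays outside the new ring), and C4–C4a is the only skeletal bond formed. No stereocentre is created. Chemoselectivity for ring A over ring B (a strained five-membered indenone closure onto a carbon activated only by alkyl groups) and over the prenyl alkenes rests on three points: the attacked carbon is ortho, ortho and para to three oxygen substituents, acyl and aryloxy groups are cis in the E isomer, and rotation about C2–C3 is easy in the ketene–oxocarbenium resonance form of the acylium ion, which feeds any Z isomer into the productive one. Regioselectivity is no issue because the two ortho carbons of the 3,5-disubstituted phenoxy ring are equivalent and the para carbon cannot reach C4, while the cold, dilute and buffered medium should spare the MOM acetals and the prenyl groups.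

Step 11
Reactants: 18 3,5,7-tris(methoxymethoxy)-2-[4-(methoxymethoxy)-3,5-bis(3-methylbut-2-enyl)phenyl]chromen-4-one
Product: 19 3,5,7-trihydroxy-2-[4-hydroxy-3,5-bis(3-methylbut-2-enyl)phenyl]chromen-4-one (target)
Conditions: aq HCl (3 M), MeOH, 40 °C, stopped at full conversion
Reagents that add atoms: none
Why: Acid-catalysed transacetalisation with methanol removes all four MOM groups as dimethoxymethane, a deprotection in routine use for prenylated flavonoids because oxocarbenium formation from the acetals is much faster in dilute acid at mild temperature than protonation of the trisubstituted alkenes.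

Compound list
1 | phloroglucinol | Oc1cc(O)cc(O)c1 | starting material
2 | 3,5-bis(methoxymethoxy)phenol | COCOc1cc(O)cc(OCOC)c1 | intermediate
3 | methyl glycolate | COC(=O)CO | starting material
4 | methyl 2-(methoxymethoxy)acetate | COCOCC(=O)OC | intermediate
5 | methyl 4-hydroxy-3,5-diiodobenzoate | COC(=O)c1cc(I)c(O)c(I)c1 | starting material
6 | methyl 3,5-diiodo-4-(methoxymethoxy)benzoate | COCOc1c(I)cc(cc1I)C(=O)OC | intermediate
7 | tributyl(3-methylbut-2-enyl)stannane | CCCC[Sn](CCCC)(CCCC)CC=C(C)C | starting material
8 | methyl 4-(methoxymethoxy)-3,5-bis(3-methylbut-2-enyl)benzoate | COCOc1c(CC=C(C)C)cc(cc1CC=C(C)C)C(=O)OC | intermediate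
9 | 4-(methoxymethoxy)-3,5-bis(3-methylbut-2-enyl)benzoic acid | COCOc1c(CC=C(C)C)cc(cc1CC=C(C)C)C(=O)O | intermediate
10 | lithium enolate of 4 (chelated, OLi and OMOM cis) | [Li+].[O-]/C(OC)=C\OCOC | intermediate
11 | 1-[4-(methoxymethoxy)-3,5-bis(3-methylbut-2-enyl)benzoyl]imidazole | COCOc1c(CC=C(C)C)cc(cc1CC=C(C)C)C(=O)n1ccnc1 | intermediate
12 | methyl 2-(methoxymethoxy)-3-[4-(methoxymethoxy)-3,5-bis(3-methylbut-2-enyl)phenyl]-3-oxopropanoate (racemic) | COC(=O)C(OCOC)C(=O)c1cc(CC=C(C)C)c(OCOC)c(CC=C(C)C)c1 | intermediate
13 | methyl (E)-2-(methoxymethoxy)-3-[4-(methoxymethoxy)-3,5-bis(3-methylbut-2-enyl)phenyl]-3-(4-methylphenyl)sulfonyloxyprop-2-enoate | COC(=O)/C(OCOC)=C(\OS(=O)(=O)c1ccc(C)cc1)c1cc(CC=C(C)C)c(OCOC)c(CC=C(C)C)c1 | intermediate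
14 | methyl (E)-3-[3,5-bis(methoxymethoxy)phenoxy]-2-(methoxymethoxy)-3-[4-(methoxymethoxy)-3,5-bis(3-methylbut-2-enyl)phenyl]prop-2-enoate | COC(=O)/C(OCOC)=C(\Oc1cc(OCOC)cc(OCOC)c1)c1cc(CC=C(C)C)c(OCOC)c(CC=C(C)C)c1 | intermediate
15 | (E)-3-[3,5-bis(methoxymethoxy)phenoxy]-2-(methoxymethoxy)-3-[4-(methoxymethoxy)-3,5-bis(3-methylbut-2-enyl)phenyl]prop-2-enoic acid | OC(=O)/C(OCOC)=C(\Oc1cc(OCOC)cc(OCOC)c1)c1cc(CC=C(C)C)c(OCOC)c(CC=C(C)C)c1 | intermediate
16 | (E)-3-[3,5-bis(methoxymethoxy)phenoxy]-2-(methoxymethoxy)-3-[4-(methoxymethoxy)-3,5-bis(3-methylbut-2-enyl)phenyl]prop-2-enoyl chloride | O=C(Cl)/C(OCOC)=C(\Oc1cc(OCOC)cc(OCOC)c1)c1cc(CC=C(C)C)c(OCOC)c(CC=C(C)C)c1 | intermediate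
17 | (E)-3-[3,5-bis(methoxymethoxy)phenoxy]-2-(methoxymethoxy)-3-[4-(methoxymethoxy)-3,5-bis(3-methylbut-2-enyl)phenyl]prop-2-enoyl trifluoromethanesulfonate | O=C(OS(=O)(=O)C(F)(F)F)/C(OCOC)=C(\Oc1cc(OCOC)cc(OCOC)c1)c1cc(CC=C(C)C)c(OCOC)c(CC=C(C)C)c1 | intermediate
18 | 3,5,7-tris(methoxymethoxy)-2-[4-(methoxymethoxy)-3,5-bis(3-methylbut-2-enyl)phenyl]chromen-4-one | CC(C)=CCc1cc(-c2oc3cc(OCOC)cc(OCOC)c3c(=O)c2OCOC)cc(CC=C(C)C)c1OCOC | intermediate
19 | 3,5,7-trihydroxy-2-[4-hydroxy-3,5-bis(3-methylbut-2-enyl)phenyl]chromen-4-one | CC(C)=CCc1cc(-c2oc3cc(O)cc(O)c3c(=O)c2O)cc(CC=C(C)C)c1O | target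

Total step count: 11
Longest linear sequence: 9 steps (5 → 6 → 8 → 9 → 12 → 13 → 14 → 15 → 18 → 19; steps 1 and 2 are side branches)

Steps most likely to fail

Step 10. The donor-stabilised acylium species may close too slowly. The activated acyl group or the pyridinium triflate would then have time to cleave MOM acetals or to acylate a prenyl alkene.

The fallback forms the same C4–C4a bond with reversed polarity in a basic medium, to which prenyl and MOM groups are inert. It sets out from acid 15. Carbodiimide coupling with diethylamine (EDC·HCl, HOBt, CH2Cl2) would give (E)-N,N-diethyl-3-[3,5-bis(methoxymethoxy)phenoxy]-2-(methoxymethoxy)-3-[4-(methoxymethoxy)-3,5-bis(3-methylbut-2-enyl)phenyl]prop-2-enamide F1.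

Treatment with LiN(iPr)2 in THF (−78 → 0 °C) should lithiate the phenoxy ring at the carbon ortho to the ether oxygen. This is amide-directed remote metalation, the anionic counterpart of the Friedel–Crafts closure known from 2-aryloxybenzamides to xanthones, helped here by the flanking OMOM group. The aryllithium adds to the cis amide carbonyl, diethylamide is lost, and the sequence comes back to the route at 18. Lithiation between the two OMOM groups is reversible in the presence of the amine and leads nowhere.

Step 8. The phenoxide may attack sulfur in place of carbon, which transfers the sulfonyl group and returns the enolate. It may also add only sluggishly to the crowded, donor-substituted β-carbon.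

The fallback replaces addition–elimination by a metal-catalysed C–O cross-coupling. It sets out from β-keto ester 12. LiN(SiMe3)2 and PhNTf2 (THF, −78 → 0 °C) would give methyl (E)-2-(methoxymethoxy)-3-[4-(methoxymethoxy)-3,5-bis(3-methylbut-2-enyl)phenyl]-3-(trifluoromethylsulfonyloxy)prop-2-enoate F2.

F2 is coupled with phenol 2 under Pd2(dba)3, 2-(di-tert-butylphosphino)biphenyl and K3PO4 in toluene at 90 °C. Zerovalent palladium adds oxidatively to the C–O bond of the enol triflate, phenoxide exchanges for triflate, and C–O reductive elimination follows, favoured by the electron-poor vinyl ligand. The sequence comes back to the route at 14.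

Step 11. Once the 4'-hydroxyl group is free, acid may promote its addition to a flanking prenyl alkene (chroman ring formation). Acid may also add methanol or water across a prenyl alkene before the last acetal has gone.

The fallback avoids Brønsted acid by exchanging the protecting groups. It sets out from 18. TMSOTf and 2,2'-bipyridyl in MeCN (0 °C → rt) should convert the four aryl-type MOM ethers, through bipyridinium-trapped methoxymethyl groups, into 3,5,7-tris(trimethylsilyloxy)-2-[4-(trimethylsilyloxy)-3,5-bis(3-methylbut-2-enyl)phenyl]chromen-4-one F3. Its silyl ethers are hydrolysed by added water at neutral pH, and the sequence comes back to the route at 19.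

Further compounds
F1 | step 10 | (E)-N,N-diethyl-3-[3,5-bis(methoxymethoxy)phenoxy]-2-(methoxymethoxy)-3-[4-(methoxymethoxy)-3,5-bis(3-methylbut-2-enyl)phenyl]prop-2-enamide | CCN(CC)C(=O)/C(OCOC)=C(\Oc1cc(OCOC)cc(OCOC)c1)c1cc(CC=C(C)C)c(OCOC)c(CC=C(C)C)c1
F2 | step 8 | methyl (E)-2-(methoxymethoxy)-3-[4-(methoxymethoxy)-3,5-bis(3-methylbut-2-enyl)phenyl]-3-(trifluoromethylsulfonyloxy)prop-2-enoate | COC(=O)/C(OCOC)=C(\OS(=O)(=O)C(F)(F)F)c1cc(CC=C(C)C)c(OCOC)c(CC=C(C)C)c1
F3 | step 11 | 3,5,7-tris(trimethylsilyloxy)-2-[4-(trimethylsilyloxy)-3,5-bis(3-methylbut-2-enyl)phenyl]chromen-4-one | CC(C)=CCc1cc(-c2oc3cc(O[Si](C)(C)C)cc(O[Si](C)(C)C)c3c(=O)c2O[Si](C)(C)C)cc(CC=C(C)C)c1O[Si](C)(C)C
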